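The constants stand for no real mixture; the run is a simulation.

A ratio of 35.0 stands between two half-lives in cedar: 1.4 h for substrate in the first step, with coupling partner as charged, is far longer than 2.4 min for intermediate going to target (forward rate alone, the way back not counted).

| flask | substrate | coupling partner | second reagent | time | remark |
|---|---|---|---|---|---|
| larch | 0.020 M (fed, over 1.60 h) | 0.0200 M | 0.0400 M | 2.0 h | a stirred flask in which substrate is dosed at a steady rate over 1.60 h without added volume, worked up at 2.0 h |
| cedar | 0.020 M | 0.0200 M | 0.0400 M | 2.0 h | everything together in a closed stirred flask, run for 2.0 h |
| maple | 0.020 M | 0.0200 M | 0.0400 M |  | one stirred flow tank at steady state, fed with the mixture as stated, mean residence time 2.0 h |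
| oak | 0.020 M | 0.0200 M | 0.0400 M |  | a single well-mixed tank run continuously and read at steady state, 20.0 h in it on average |

    substrate + coupling partner → intermediate (k1 = 0.41 M⁻¹ min⁻¹)
    target → over-reaction product (k2 = 3.0 × 10⁻⁵ min⁻¹)
    second reagent + intermediate ⇌ target (K3 = 26 M⁻¹, k3 = 7.2 M⁻¹ min⁻¹)

1. the set-up with the highest amount of intermediate at the outlet or at the end, in percent of the substrate put in ("none" if the first two lie within 2 percentage points) (larch / cedar / maple / oak / none)
2. amount of intermediate at the outlet or at the end, in percent of the substrate put in, larch
3. amount of intermediate at the outlet or at the end, in percent of the substrate put in, cedar
4. amount of intermediate at the outlet or at the end, in percent of the substrate put in, maple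
5. amount of intermediate at the outlet or at the end, in percent of the substrate put in, oak

- the stated concentrations are those of everything mixed, before any reaction; amounts are the same in each set-up
- the feed brings no volume worth counting
- run time (larch): 2.0 h

1. Target's own half-life, 16 d, is far longer than the 20.0 h spent on average in oak, so this reckoning sets the over-reaction aside.

2. The first step, with the longer of the two opening half-lives, is taken as the rate-limiting step, and intermediate and target balance behind it.

3. Converted substrate divides accordingly. The equilibrium constant times charged [second reagent] is 1.0, so the equilibrium share, the fraction of converted substrate standing as intermediate, one over one plus that product, is 0.490.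

4. Charges of substrate and coupling partner are equal, so one number measures conversion: rate constant times charge times time, 0.984 for cedar and maple. Cedar keeps one over one plus that number. The tanks solve a quadratic for what remains. Larch is treated crudely as a closed flask, its substrate present on average for 1.20 h.

5. Share times conversion gives larch 18.2%, cedar 24.3%, maple 18.6% and oak 35.7%, so this reckoning picks oak.

6. The forecast names oak, with 18.8% for larch, 26% for cedar, 19.8% for maple and 38.5% for oak, on the ground that the “long-residence tank gets much the highest conversion”. Its order matches this reckoning; its figures differ.

7. The simulation gives oak: larch 18.8%, cedar 26.0%, maple 19.7%, oak 38.5%.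

Intermediate in oak stands at 38.5% through the undoing of target into second reagent and intermediate; without that return, oak holds 0.329%. The share can follow [second reagent] as read. Larch at the end, with substrate at 63.8% of the charge and second reagent at 91% of its own, gets 18.6% against 18.8%. Larch read at 8.0 h, with substrate at 22.1% and second reagent at 82.0%, gets 42.0%, and that flask holds 41.9%.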